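Ring A is C1–C5 plus C10 (C4 bears =CH2, C5 is the fusion CH, C10 the fusion carbon whose methyl is C14). Ring B is C5–C10 (C8 is CH–CH3, C9 bears CH3 and the C11H2–quinone arm).
Enabling feature: C9 and C10, the adjacent quaternary atoms of ring B, become the termini of a [3,3] array C10=C14–O–C7–C8=C9 once C14 is a carboxyl carbon bound through oxygen to C7. C9–C10 is therefore the Claisen bond of a δ-lactone (C14, O, C7, C6, C5, C10) carrying a C8=C9 alkenyl group on C7.
Retrosynthetic cuts, in order: quinone O–CH3 and oxidation level, C4=CH2, C11–aryl, H2 across C7=C8, C14 (CH3 back to CO2H), C9–C10 (key), C14–O, C7–C8, C5–C6, C10–C14.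
Forward: ring A is cyclohexenone. C14 (as an alkenyl carbon) and C6–C7 enter by conjugate addition then alkylation, the C8–C9–C11 unit is joined at C7, and the lactone ring is closed. Ring B arises from the lactone in the rearrangement, and the arene is attached at C11 and oxidised last.
Stereochemistry: Rh/(S)-BINAP sets C10, which relays to C5 by trans alkylation and is then erased. CBS reduction sets C7. In the key step C7 hands chirality back to C10 and the (Z)-alkene sets C9. C11–OH-directed hydrogenation sets C8.

Key step: step 10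

Remark 1: α/β refer to the target drawn with the C10 methyl (C14) β. The target then has H5 α, C9–CH3 β, C11 α and C8–CH3 β, which is (5S,8S,9R,10S) in the numbering above.
Remark 2: (S)-BINAP is assumed to show the sense of induction established for aryl- and alkenylrhodium additions to cyclohex-2-enone, where the (S)-ligand gives the (S)-3-substituted ketone series.
Remark 3: C10 of 13–17 is drawn trans but has no consequence, because it becomes sp2 in step 10. Compounds 30 and 31 are carried as C11 epimers, and that centre is removed in step 19.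

Step 1
Reactants: 1 but-2-yn-1-ol
Product: 3 (Z)-3-iodo-2-methylbut-2-en-1-ol, via oxamagnesacycle 2 (not isolated)
Conditions: CH3MgBr (3 equiv), CuI (10 mol %), THF, 0 °C to rt; then I2, THF, −20 to 0 °C
Reagents that add atoms: methylmagnesium bromide, C[Mg]Br; iodine, II
Why: Copper-catalysed anti-carbomagnesiation of the propargylic alkoxide puts CH3 on the carbon next to CH2O (future C9) and magnesium on future C8 inside a five-membered chelate, so iodinolysis with retention leaves I cis to CH2OH, i.e. the (Z)-tetrasubstituted alkene.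

Step 2
Reactants: 3 (Z)-3-iodo-2-methylbut-2-en-1-ol
Product: 4 (Z)-3-iodo-2-methylbut-2-en-1-yl 4-methoxybenzyl ether
Conditions: NaH, 4-methoxybenzyl chloride, Bu4NI (cat.), THF/DMF, 0 °C to rt
Reagents that add atoms: 4-methoxybenzyl chloride, COc1ccc(CCl)cc1
Why: This is a Williamson etherification, and a benzyl-type ether is chosen because it cannot undergo the O-to-C silyl shift open to cis-γ-silyloxy alkenyllithiums and it survives the hot KOH of step 13.

Step 3
Reactants: 5 hex-1-yne; 6 cyclohex-2-en-1-one
Product: 8 (R)-trimethyl{[3-((E)-hex-1-en-1-yl)cyclohex-1-en-1-yl]oxy}silane (C10–H β), via hexenylzirconocene chloride 7 (not isolated)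
Conditions: Cp2ZrHCl, THF, rt; then [Rh(cod)(MeCN)2]BF4 (5 mol %), (S)-2,2'-bis(diphenylphosphino)-1,1'-binaphthyl ((S)-BINAP, 6 mol %), 6, Me3SiCl, THF, rt
Reagents that add atoms: chlorotrimethylsilane, C[Si](C)(C)Cl; Cp2ZrHCl, [H][Zr](Cl)(C1C=CC=C1)C1C=CC=C1 (zirconium stays in 7 only)
Why: Syn hydrozirconation followed by rhodium-catalysed asymmetric 1,4-addition of the alkenylzirconocene with silyl trapping sets C10 through the (S)-BINAP-bound alkenylrhodium and stores the enolate regiochemistry (C4=C5) as the enol silane; only the first alkenyl carbon (C14) is kept later.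

Step 4
Reactants: 8 enol silane; 9 2-bromo-N-methoxy-N-methylacetamide
Product: 11 2-[(1R,2R)-2-((E)-hex-1-en-1-yl)-6-oxocyclohexyl]-N-methoxy-N-methylacetamide (trans; H5 α and H10 β), via lithium enolate 10 (not isolated)
Conditions: CH3Li, THF, 0 °C; then 9, DMPU, −78 to −20 °C
Reagents that add atoms: methyllithium, [Li]C (lithium stays in 10 only)
Why: Si–O cleavage releases the regiodefined lithium enolate, and its SN2 alkylation by the activated bromide occurs anti to the C10 alkenyl group, giving the trans-2,3-disubstituted ketone, which is also the thermodynamic isomer, and thereby setting C5.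

Step 5
Reactants: 11 trans keto amide
Product: 12 2-[(6R,7R)-7-((E)-hex-1-en-1-yl)-1,4-dioxaspiro[4.5]decan-6-yl]-N-methoxy-N-methylacetamide
Conditions: Me3SiOCH2CH2OSiMe3, Me3SiOSO2CF3 (5 mol %), CH2Cl2, −78 to −20 °C
Reagents that add atoms: 1,2-bis(trimethylsilyloxy)ethane, C[Si](C)(C)OCCO[Si](C)(C)C
Why: Aprotic low-temperature ketalisation with the bis-silyl glycol ether is driven by disiloxane formation and does not enolise the ketone, so C5 is kept and is no longer epimerisable afterwards.

Step 6
Reactants: 12 ketal amide
Product: 13 methyl (6R,7S)-6-{2-[methoxy(methyl)amino]-2-oxoethyl}-1,4-dioxaspiro[4.5]decane-7-carboxylate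
Conditions: O3, NaOH (2.5 M in MeOH), CH2Cl2, −78 °C; then H2O/Et2O
Reagents that add atoms: ozone, [O-][O+]=O; methanol, CO
Why: Ozonolysis in methanolic NaOH turns both alkene carbons directly into methyl esters (via methoxy hydroperoxide dehydration and hemiacetal oxidation), which delivers C14 at the carboxyl level, differentiated from the C7 amide, under conditions that leave ketal and amide intact.

Step 7
Reactants: 4 (Z)-alkenyl iodide; 13 ester amide
Product: 15 methyl (6R,7S)-6-[(Z)-5-(4-methoxybenzyloxy)-3,4-dimethyl-2-oxopent-3-en-1-yl]-1,4-dioxaspiro[4.5]decane-7-carboxylate, via alkenyllithium 14 (not isolated)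
Conditions: 4, t-BuLi (2 equiv), Et2O, −78 °C; then 13, THF, −78 °C; aq. NH4Cl
Reagents that add atoms: tert-butyllithium, [Li]C(C)(C)C (lithium stays in 14 only)
Why: Iodine–lithium exchange proceeds with retention of alkene geometry, and the Weinreb ketone synthesis stops at the chelated adduct; the bulky nucleophile should attack the CH2-bound amide in preference to the α-branched ring ester.

Step 8
Reactants: 15 (Z)-enone ester
Product: 16 methyl (6R,7S)-6-[(2S,3Z)-2-hydroxy-5-(4-methoxybenzyloxy)-3,4-dimethylpent-3-en-1-yl]-1,4-dioxaspiro[4.5]decane-7-carboxylate (7S)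
Conditions: (3aR)-1-methyl-3,3-diphenyltetrahydro-1H,3H-pyrrolo[1,2-c][1,3,2]oxazaborole ((R)-Me-CBS, 0.3 equiv), BH3·SMe2, toluene, −40 °C; MeOH
Reagents that add atoms: none
Why: In the Corey–Bakshi–Shibata reduction the fully substituted alkenyl group acts as the large substituent and C6H2 as the small one, so the (R)-catalyst should deliver hydride to give the (7S)-carbinol under reagent control while the ester and the tetrasubstituted alkene stay untouched.

Step 9
Reactants: 16 (7S)-hydroxy ester
Product: 17 (3S,4aR,8aS)-3-[(Z)-4-(4-methoxybenzyloxy)-3-methylbut-2-en-2-yl]hexahydrospiro[isochromane-5,2'-[1,3]dioxolan]-1-one (trans-fused δ-lactone; 5R,7S,10S; alkenyl group α, cis to H5)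
Conditions: 1,8-diazabicyclo[5.4.0]undec-7-ene (DBU, 0.3 equiv), 4 Å molecular sieves, toluene, 80 °C
Reagents that add atoms: none
Why: Base-catalysed intramolecular transesterification closes the six-membered lactone from two equatorial arms on ring A, uptake of methanol by the sieves drives it, and acid is avoided because the C7 allylic alcohol ionises easily.

Step 10
Reactants: 17 alkenyl δ-lactone
Product: 20 trans-fused octalin acid (5R,9R,10R): 4,4-ethylenedioxy-8,9-dimethyl-9-(4-methoxybenzyloxymethyl)-Δ7-octalin-10-carboxylic acid (CO2H β; H5 α; C9–CH3 β; C11 α), via silyl ketene acetal 18 (not isolated), via trimethylsilyl ester 19 (not isolated)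
Conditions: LiN(i-Pr)2, THF, −78 °C; Me3SiCl/Et3N, −78 to 0 °C; solvent exchange to toluene, 110 °C (sealed); then 10 % aq. citric acid/THF, rt
Reagents that add atoms: chlorotrimethylsilane, C[Si](C)(C)Cl (silicon stays in 18 and 19 only)
Why: LiN(i-Pr)2 removes the only acidic proton (C10–H) and O-silylation gives the ring-locked ketene acetal 18, a 6-silyloxy-2-alkenyl-3,4-dihydro-2H-pyran, which undergoes a concerted suprafacial [3,3] shift across C10=C14–O–C7–C8=C9 that makes C9–C10, breaks C7–O and moves the alkene to C7=C8. The closest known reaction type is the Ireland–Claisen rearrangement of alkenyl lactone silyl ketene acetals to cycloalkenecarboxylic acids, taken together with acyclic Ireland–Claisen constructions of vicinal quaternary carbons. Ring B (C5–C10) closes through the sigmatropic bond formation itself: because C10 and C7 are already tied by C5–C6, the six reacting atoms can only stack as a boat (bicyclo[2.2.2]octene-like, C7 and C10 as bridgeheads), and a chair is geometrically out of reach. C10 is set by chirality transfer from C7, since the alkenyl group stands on the α face cis to H5, C9 bonds to the α face of C10, C14 is pushed β and the ring fusion becomes trans. C9 is set by the alkene geometry, since in the boat the substituent cis to C7 (C11) lies under C5 and ends anti to C14 while the C9 methyl ends cis to C14. The step needs O- rather than C-silylation, a single ketene acetal geometry and rearrangement faster than C7–O ionisation, and these are secured by the fully substituted enolate carbon, by the ring, and by the non-polar medium together with the irreversible exchange of a lactone C–O bond for a carboxylate.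

Step 11
Reactants: 20 octalin acid
Product: 21 C14 primary alcohol (5R,9R,10R; C10–CH2OH β)
Conditions: LiAlH4, THF, 0 °C to reflux; H2O/NaOH work-up
Reagents that add atoms: none
Why: LiAlH4 reduction reaches even tertiary, neopentyl carboxylic acids on heating, and ketal, benzyl-type ether and isolated alkene are inert to it.

Step 12
Reactants: 21 C14 alcohol
Product: 22 C14 aldehyde (5R,9R,10R; C10–CHO β)
Conditions: Dess–Martin periodinane, NaHCO3, CH2Cl2, rt
Reagents that add atoms: none
Why: Dess–Martin oxidation works well on hindered neopentyl alcohols under buffered neutral conditions, and the aldehyde has no α-hydrogen to epimerise.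

Step 13
Reactants: 22 C14 aldehyde
Product: 24 C14 methyl compound (5R,9R,10S; C10–CH3 β; C11 still a 4-methoxybenzyl ether), via hydrazone 23 (not isolated)
Conditions: N2H4·H2O, KOH, diethylene glycol, 130 °C, then distil to 200 °C
Reagents that add atoms: hydrazine hydrate, NN (nitrogen stays in 23 only)
Why: The Wolff–Kishner reduction (Huang-Minlon procedure) is the classical way from an angular aldehyde to an angular methyl group, needs only the small nucleophile hydrazine, and meets only base-stable groups here.

Step 14
Reactants: 24 4-methoxybenzyl ether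
Product: 25 C11 primary alcohol (5R,9R,10S; C9–CH2OH α; C7=C8 intact)
Conditions: DDQ, CH2Cl2/pH 7 buffer, 0 °C to rt
Reagents that add atoms: none
Why: Oxidative cleavage of the electron-rich benzyl ether by hydride abstraction and hydrolysis frees the directing hydroxyl group without touching the trisubstituted alkene or the buffered ketal.

Step 15
Reactants: 25 homoallylic alcohol
Product: 26 saturated alcohol (5R,8S,9R,10S; H8 α; C8–CH3 β)
Conditions: H2 (1–10 atm), [Ir(cod)(PCy3)(py)]PF6 (10 mol %), CH2Cl2, rt
Reagents that add atoms: none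
Why: In this hydroxyl-directed homogeneous hydrogenation the cationic iridium centre binds the α-oriented C11–OH and delivers both hydrogens to the α face of C7=C8, which sets C8 with its methyl β against the thermodynamic preference, with the axial C14 methyl shielding the β face as well.

Step 16
Reactants: 26 saturated alcohol
Product: 27 C11 aldehyde (5R,8S,9R,10S)
Conditions: Dess–Martin periodinane, NaHCO3, CH2Cl2, rt
Reagents that add atoms: none
Why: Dess–Martin oxidation gives a non-enolisable neopentyl aldehyde, so no stereocentre is at risk.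

Step 17
Reactants: 27 C11 aldehyde; 28 1,2,4,5-tetramethoxybenzene
Product: 30 C11 aryl carbinol (2,3,5,6-tetramethoxyphenyl; C11 epimers), via aryllithium 29 (not isolated)
Conditions: 28, n-BuLi, TMEDA, THF, 0 °C to rt; then 27, −78 to 0 °C
Reagents that add atoms: n-butyllithium, [Li]CCCC (lithium stays in 29 only)
Why: Directed ortho-lithiation between two methoxy groups is unambiguous in the symmetric arene, and 1,2-addition is the only course open to an aldehyde that can be neither enolised nor reduced by the reagent; this is the standard way to join arenes to neopentyl decalin aldehydes.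

Step 18
Reactants: 30 aryl carbinol
Product: 31 O-(C11) S-methyl xanthate
Conditions: NaH, THF, 0 °C; CS2; CH3I, rt
Reagents that add atoms: carbon disulfide, S=C=S; iodomethane, CI
Why: Xanthate formation uses the small electrophile CS2 at the hindered alkoxide, and thermal syn-elimination is impossible because C9 bears no hydrogen.

Step 19
Reactants: 31 xanthate
Product: 32 C11 methylene compound (5R,8S,9R,10S; tetramethoxybenzyl on C9 α; ketal intact)
Conditions: Bu3SnH, 2,2'-azobis(isobutyronitrile) (cat.), toluene, reflux
Reagents that add atoms: none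
Why: The Barton–McCombie deoxygenation passes through a stabilised benzylic radical that has no alkene within reach and avoids the cation, and hence the 1,2-shifts, that ionic reduction next to quaternary C9 would invite.

Step 20
Reactants: 32 ketal
Product: 33 C4 ketone (5R,8S,9R,10S; trans-decalone)
Conditions: pyridinium p-toluenesulfonate (0.2 equiv), acetone/H2O 10:1, 50 °C
Reagents that add atoms: water, O
Why: Mildly acid-catalysed ketal hydrolysis, helped by relief of strain next to C5, is much faster than acid enolisation, so H5 α should be retained.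

Step 21
Reactants: 33 C4 ketone
Product: 34 exocyclic alkene (5S,8S,9R,10S; C4=CH2)
Conditions: Zn, CH2Br2, TiCl4 (pre-aged reagent), THF/CH2Cl2, 0 °C to rt
Reagents that add atoms: dibromomethane, BrCBr
Why: The Lombardo methylenation uses a non-basic gem-dimetallic reagent that is known to convert epimerisable ketones to methylene compounds without enolisation, which protects the C5 centre.

Step 22
Reactants: 34 tetramethoxyarene
Product: 35 3-alkyl-2,5-dimethoxy-1,4-benzoquinone
Conditions: (NH4)2Ce(NO3)6 (2.5 equiv), MeCN/H2O, 0 °C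
Reagents that add atoms: water, O
Why: Oxidative demethylation by tetravalent cerium converts one para-dimethoxy pair to the quinone, the two pairs are equivalent by symmetry so a single quinone results, and the short cold reaction spares the 1,1-disubstituted alkene.

Step 23
Reactants: 35 dimethoxyquinone
Product: 36 3-alkyl-2,5-dihydroxy-1,4-benzoquinone
Conditions: KOH (2 M aq.), EtOH, argon, 60 °C; then cold 1 M HCl to pH 2, immediate extraction
Reagents that add atoms: potassium hydroxide, [K+].[OH-]
Why: Both methoxy groups are vinylogous esters and are exchanged for hydroxide by addition–elimination (vinylogous saponification) under basic conditions that cannot isomerise the exocyclic alkene.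

Step 24
Reactants: 36 dihydroxyquinone
Product: 37 target, 2-hydroxy-5-methoxy-3-{[(1R,2S,4aS,8aS)-1,2,8a-trimethyl-5-methylidenedecahydronaphthalen-1-yl]methyl}cyclohexa-2,5-diene-1,4-dione
Conditions: (CH3O)2SO2 (1.0 equiv), K2CO3, acetone, rt
Reagents that add atoms: dimethyl sulfate, COS(=O)(=O)OC
Why: In this selective O-alkylation the vinylogous carboxylate flanking the ring CH is unhindered whereas the one flanking the neopentyl C11 arm is shielded, and methylation at either oxygen of the open unit gives the same 2-hydroxy-5-methoxy quinone, as known for 3-alkyl-2,5-dihydroxybenzoquinones.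

Compound list
1 | but-2-yn-1-ol | CC#CCO | starting material
2 | 3,4-dimethyl-2,5-dihydro-1,2-oxamagnesole (chelated alkenylmagnesium alkoxide) | CC1=C(C)CO[Mg]1 | intermediate
3 | (Z)-3-iodo-2-methylbut-2-en-1-ol | I/C(C)=C(C)\CO | intermediate
4 | (Z)-3-iodo-2-methylbut-2-en-1-yl 4-methoxybenzyl ether | I/C(C)=C(C)\COCc1ccc(OC)cc1 | intermediate
5 | hex-1-yne | C#CCCCC | starting material
6 | cyclohex-2-en-1-one | O=C1C=CCCC1 | starting material
7 | (E)-hex-1-en-1-ylzirconocene chloride | CCCC/C=C/[Zr](Cl)(C1C=CC=C1)C1C=CC=C1 | intermediate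
8 | (R)-trimethyl{[3-((E)-hex-1-en-1-yl)cyclohex-1-en-1-yl]oxy}silane | C[Si](C)(C)OC1=C[C@@H](/C=C/CCCC)CCC1 | intermediate
9 | 2-bromo-N-methoxy-N-methylacetamide | CON(C)C(=O)CBr | starting material
10 | lithium (R)-3-((E)-hex-1-en-1-yl)cyclohex-1-en-1-olate | [Li]OC1=C[C@@H](/C=C/CCCC)CCC1 | intermediate
11 | 2-[(1R,2R)-2-((E)-hex-1-en-1-yl)-6-oxocyclohexyl]-N-methoxy-N-methylacetamide | CON(C)C(=O)C[C@H]1C(=O)CCC[C@@H]1/C=C/CCCC | intermediate
12 | 2-[(6R,7R)-7-((E)-hex-1-en-1-yl)-1,4-dioxaspiro[4.5]decan-6-yl]-N-methoxy-N-methylacetamide | CON(C)C(=O)C[C@H]1C2(OCCO2)CCC[C@@H]1/C=C/CCCC | intermediate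
13 | methyl (6R,7S)-6-{2-[methoxy(methyl)amino]-2-oxoethyl}-1,4-dioxaspiro[4.5]decane-7-carboxylate | CON(C)C(=O)C[C@H]1C2(OCCO2)CCC[C@@H]1C(=O)OC | intermediate
14 | (E)-4-(4-methoxybenzyloxy)-3-methylbut-2-en-2-yllithium | [Li]/C(C)=C(C)\COCc1ccc(OC)cc1 | intermediate
15 | methyl (6R,7S)-6-[(Z)-5-(4-methoxybenzyloxy)-3,4-dimethyl-2-oxopent-3-en-1-yl]-1,4-dioxaspiro[4.5]decane-7-carboxylate | O=C(C[C@H]1C2(OCCO2)CCC[C@@H]1C(=O)OC)/C(C)=C(C)\COCc1ccc(OC)cc1 | intermediate
16 | methyl (6R,7S)-6-[(2S,3Z)-2-hydroxy-5-(4-methoxybenzyloxy)-3,4-dimethylpent-3-en-1-yl]-1,4-dioxaspiro[4.5]decane-7-carboxylate | O[C@@H](C[C@H]1C2(OCCO2)CCC[C@@H]1C(=O)OC)/C(C)=C(C)\COCc1ccc(OC)cc1 | intermediate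
17 | trans-fused alkenyl δ-lactone (5R,7S,10S), C4 dioxolane, alkenyl α | O=C1O[C@@H](C[C@H]2C3(OCCO3)CCC[C@H]12)/C(C)=C(C)\COCc1ccc(OC)cc1 | intermediate
18 | trimethylsilyl ketene acetal of 17 (5R,7S; C10=C14) | C[Si](C)(C)OC1=C2CCCC3(OCCO3)[C@@H]2C[C@H](O1)/C(C)=C(C)\COCc1ccc(OC)cc1 | intermediate
19 | trimethylsilyl ester of 20 | C[Si](C)(C)OC(=O)[C@]12CCCC3(OCCO3)[C@@H]1CC=C(C)[C@@]2(C)COCc1ccc(OC)cc1 | intermediate
20 | trans-fused octalin C14 acid (5R,9R,10R) | O=C(O)[C@]12CCCC3(OCCO3)[C@@H]1CC=C(C)[C@@]2(C)COCc1ccc(OC)cc1 | intermediate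
21 | C14 primary alcohol (5R,9R,10R) | OC[C@]12CCCC3(OCCO3)[C@@H]1CC=C(C)[C@@]2(C)COCc1ccc(OC)cc1 | intermediate
22 | C14 aldehyde (5R,9R,10R) | O=C[C@]12CCCC3(OCCO3)[C@@H]1CC=C(C)[C@@]2(C)COCc1ccc(OC)cc1 | intermediate
23 | C14 hydrazone | NN=C[C@]12CCCC3(OCCO3)[C@@H]1CC=C(C)[C@@]2(C)COCc1ccc(OC)cc1 | intermediate
24 | C14 methyl octalin, C11 4-methoxybenzyl ether (5R,9R,10S) | C[C@]12CCCC3(OCCO3)[C@@H]1CC=C(C)[C@@]2(C)COCc1ccc(OC)cc1 | intermediate
25 | C11 alcohol, C7=C8 octalin (5R,9R,10S) | C[C@]12CCCC3(OCCO3)[C@@H]1CC=C(C)[C@@]2(C)CO | intermediate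
26 | saturated C11 alcohol (5R,8S,9R,10S) | C[C@]12CCCC3(OCCO3)[C@@H]1CC[C@H](C)[C@@]2(C)CO | intermediate
27 | C11 aldehyde (5R,8S,9R,10S) | C[C@]12CCCC3(OCCO3)[C@@H]1CC[C@H](C)[C@@]2(C)C=O | intermediate
28 | 1,2,4,5-tetramethoxybenzene | COc1cc(OC)c(OC)cc1OC | starting material
29 | 2,3,5,6-tetramethoxyphenyllithium | [Li]c1c(OC)c(OC)cc(OC)c1OC | intermediate
30 | C11 (2,3,5,6-tetramethoxyphenyl)carbinol, C11 epimers | C[C@]12CCCC3(OCCO3)[C@@H]1CC[C@H](C)[C@@]2(C)C(O)c1c(OC)c(OC)cc(OC)c1OC | intermediate
31 | C11 O-alkyl S-methyl xanthate, C11 epimers | C[C@]12CCCC3(OCCO3)[C@@H]1CC[C@H](C)[C@@]2(C)C(OC(=S)SC)c1c(OC)c(OC)cc(OC)c1OC | intermediate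
32 | C11 methylene tetramethoxyarene, C4 ketal (5R,8S,9R,10S) | C[C@]12CCCC3(OCCO3)[C@@H]1CC[C@H](C)[C@@]2(C)Cc1c(OC)c(OC)cc(OC)c1OC | intermediate
33 | C4 ketone (5R,8S,9R,10S) | O=C1CCC[C@@]2(C)[C@H]1CC[C@H](C)[C@@]2(C)Cc1c(OC)c(OC)cc(OC)c1OC | intermediate
34 | C4 methylidene tetramethoxyarene (5S,8S,9R,10S) | C=C1CCC[C@@]2(C)[C@H]1CC[C@H](C)[C@@]2(C)Cc1c(OC)c(OC)cc(OC)c1OC | intermediate
35 | 3-alkyl-2,5-dimethoxy-1,4-benzoquinone | C=C1CCC[C@@]2(C)[C@H]1CC[C@H](C)[C@@]2(C)CC1=C(OC)C(=O)C=C(OC)C1=O | intermediate
36 | 3-alkyl-2,5-dihydroxy-1,4-benzoquinone | C=C1CCC[C@@]2(C)[C@H]1CC[C@H](C)[C@@]2(C)CC1=C(O)C(=O)C=C(O)C1=O | intermediate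
37 | CNP0109104.1 (5S,8S,9R,10S) | C=C1CCC[C@@]2(C)[C@H]1CC[C@H](C)[C@@]2(C)CC1=C(O)C(=O)C=C(OC)C1=O | target

Total step count: 24. Longest linear sequence: 22 (steps 3–24). Steps 1–2 form the side branch that joins at step 7.

Steps most likely to fail

Step 10. The trimethylsilyl ketene acetal may desilylate, ionise at the allylic C7–O bond or eliminate before the crowded boat transition state joining two fully substituted carbons is reached.
- The fallback sets out from 17 and returns at 22. It makes the same C9–C10 bond one oxidation level lower, from an allyl vinyl ether that tolerates much higher temperatures than a silyl ketene acetal.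
- 17 is reduced with i-Bu2AlH (toluene, −78 °C) to the C14 lactol F1.
- CH3SO2Cl/Et3N (CH2Cl2, 0 °C to reflux) dehydrates it to the 2-alkenyl-3,4-dihydro-2H-pyran F2.
- Heating in base-washed glass (1,2-dichlorobenzene, 180–200 °C) should bring about the known thermal Claisen rearrangement of 2-alkenyldihydropyrans to cyclohexenecarbaldehydes. It would pass through the same tether-enforced boat and give aldehyde 22 directly, so steps 11 and 12 drop out.

Step 21 (together with the unmasking in step 20). Enolisation of the C4 ketone toward C5 may erode the trans ring fusion. The fusion is not clearly favoured thermodynamically because of the 1,3-diaxial C14/C8 methyl pair, and carbonyl attack next to the ring fusion may be sluggish.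
- The fallback sets out from 33 and returns at 34. It replaces direct methylenation by an addition–elimination sequence (Peterson olefination).
- Me3SiCH2Li with anhydrous CeCl3 (THF, −78 °C) adds as an essentially non-basic nucleophile to give the β-hydroxysilane F4. Its C4 configuration is of no consequence.
- KH (THF, rt) then eliminates it to 34.

Step 13. Hydrazone formation may be slow at an aldehyde wedged between the ring fusion and quaternary C9, azine formation may compete, and the hydrazone may decompose incompletely.
- The fallback sets out from 21 and returns at 25. It removes the C14 oxygen reductively at the alcohol level.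
- 21 is converted with n-BuLi and ClP(O)(NMe2)2 (THF/TMEDA) into the tetramethylphosphorodiamidate F3.
- Li in EtNH2/t-BuOH (0 °C) cleaves the neopentyl C–O bond, a deoxygenation developed for hindered primary alcohols. It removes the 4-methoxybenzyl ether in the same operation, so 25 is reached and steps 12–14 drop out.

Further compounds
F1 | step 10 | C14 lactol of 17 (anomeric mixture) | OC1O[C@@H](C[C@H]2C3(OCCO3)CCC[C@H]12)/C(C)=C(C)\COCc1ccc(OC)cc1
F2 | step 10 | 2-alkenyl-3,4-dihydro-2H-pyran (C14H=C10 enol ether; 5R,7S) | C1=C2CCCC3(OCCO3)[C@@H]2C[C@H](O1)/C(C)=C(C)\COCc1ccc(OC)cc1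
F3 | step 13 | C14 N,N,N',N'-tetramethylphosphorodiamidate of 21 | CN(C)P(=O)(N(C)C)OC[C@]12CCCC3(OCCO3)[C@@H]1CC=C(C)[C@@]2(C)COCc1ccc(OC)cc1
F4 | step 21 | C4 β-hydroxysilane (C4 configuration open) | C[Si](C)(C)CC1(O)CCC[C@@]2(C)[C@H]1CC[C@H](C)[C@@]2(C)Cc1c(OC)c(OC)cc(OC)c1OC
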